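**Plan**

- Retrosynthesis: after removal of the two MOM ethers, ring C is cut at C4–C4a (aryl–carbonyl) and at O1–C8a (aryl ether). This leaves a ring A aryne (C4a≡C8a, with the C8 prenyl group and the C5/C7 oxygens in place) and an open-chain (S)-3-aryl-3-silyloxy Weinreb amide carrying ring B, ring D, C2, C3 and C4.
- Forward, ring A: phloroglucinol is bis-MOM protected and carbamoylated; two carbamate-directed ortho-metalations in one flask put SiMe3 at C4a and then prenyl at C8; the carbamate is then exchanged for triflate.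
- Forward, rings B and D: ring D is closed by a propargyl ether Claisen rearrangement, prenyl is added by Stille coupling, and the C3–C4 unit by Claisen condensation.
- Union: fluoride sets free the C2 alkoxide and the aryne. The C5 oxygen next to C4a polarizes the C4a≡C8a bond, so O1 adds at C8a and the carbanion appears at C4a, six atoms from the amide carbonyl C4, which it acylates to close ring C.
- Stereochemistry: the single stereocenter C2 (S) comes from asymmetric transfer hydrogenation of the β-keto amide and is kept with retention, since its C–O bond is never broken; acid removes the MOM groups last.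

Key step: step 11

Remark: flavanone numbering is used throughout (O1, C2, C3, C4, C4a, C5 to C8, C8a; ring A is the phloroglucinol ring, ring C the pyranone ring, ring B the pendant aryl ring, ring D its fused dimethylpyran ring), and the C2 configuration of the given structure is S.

**Route**

Step 1
Reactants: 1 phloroglucinol
Product: 2 3,5-bis(methoxymethoxy)phenol
Conditions: MOMCl (2.0 equiv), iPr2NEt, DMF, 0 °C → rt; chromatographic separation from the mono- and tris-ethers, which are recycled
Reagents that add atoms: chloromethyl methyl ether (MOMCl), COCCl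
Why: Williamson-type O-alkylation is statistical over three equivalent hydroxyls, so two equivalents of MOMCl should give the bis-ether as the main, separable product, and the MOM groups later serve as ortho-directors and as fluoride-stable protection.

Step 2
Reactants: 2 3,5-bis(methoxymethoxy)phenol
Product: 3 3,5-bis(methoxymethoxy)phenyl N-isopropylcarbamate
Conditions: i-PrNCO, Et3N (cat.), CH2Cl2, rt
Reagents that add atoms: isopropyl isocyanate, CC(C)N=C=O
Why: Amine-catalyzed addition of the phenol to the isocyanate (carbamoylation) should be clean and installs an N-monosubstituted carbamate that is the strongest ortho-director on the ring and can later be removed by mild E1cB cleavage.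

Step 3
Reactants: 3 3,5-bis(methoxymethoxy)phenyl N-isopropylcarbamate, 4 prenyl bromide
Product: 10 3,5-bis(methoxymethoxy)-2-(3-methylbut-2-en-1-yl)-6-(trimethylsilyl)phenyl N-isopropylcarbamate, via N-silyl carbamate 5 (not isolated), via first aryllithium 6 (not isolated), via C-silylated N-silyl carbamate 7 (not isolated), via second aryllithium 8 (not isolated), via prenylated N-silyl carbamate 9 (not isolated)
Conditions: TBSOTf, TMEDA, Et2O, 0 °C → rt; n-BuLi (2.1 equiv), TMEDA, −78 °C; TMSCl (1.1 equiv), −78 → 0 °C; n-BuLi (1.2 equiv), −78 °C; CuBr·SMe2 (10 mol %), 4, −78 → −20 °C; aq NaHSO4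
Reagents that add atoms: chlorotrimethylsilane (TMSCl), C[Si](C)(C)Cl
Why: Iterative directed ortho-metalation on the in situ N-silylated carbamate (one equivalent of n-BuLi is consumed by the ammonium triflate left from the N-silylation) should first lithiate one of the two equivalent positions flanked by the carbamate and a MOM ether, the carbamate outranking the doubly MOM-flanked C–H, and the limiting TMSCl quench gives 7, which is kept N-protected and lithiated again in the same flask at the only remaining carbamate-flanked position; copper-catalyzed SN2 allylation with prenyl bromide at low temperature (which holds back anionic Fries migration of the carbamoyl group) then places the prenyl group at the future C8 after the ring lithiations are over, and the N–Si bond is hydrolyzed only once, on the acidic work-up.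

Step 4
Reactants: 10 3,5-bis(methoxymethoxy)-2-(3-methylbut-2-en-1-yl)-6-(trimethylsilyl)phenyl N-isopropylcarbamate
Product: 12 3,5-bis(methoxymethoxy)-2-(3-methylbut-2-en-1-yl)-6-(trimethylsilyl)phenyl trifluoromethanesulfonate, via silylphenol 11 (not isolated)
Conditions: DBU, Et2NH, MeCN, 40 °C; then PhNTf2, rt
Reagents that add atoms: N-phenylbis(trifluoromethanesulfonimide) (PhNTf2), O=S(=O)(N(c1ccccc1)S(=O)(=O)C(F)(F)F)C(F)(F)F
Why: E1cB cleavage of the N-monosubstituted carbamate (the expelled isopropyl isocyanate is trapped by Et2NH) frees the hindered phenoxide, which is triflated in the same flask to give the ortho-silyl aryl triflate that releases the C4a≡C8a aryne with fluoride.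

Step 5
Reactants: 13 methyl 3-bromo-4-hydroxybenzoate, 14 3-chloro-3-methylbut-1-yne
Product: 15 methyl 3-bromo-4-[(2-methylbut-3-yn-2-yl)oxy]benzoate
Conditions: DBU, CuCl2·2H2O (0.5 mol %), MeCN, 0 °C → rt
Reagents that add atoms: none
Why: Copper-catalyzed propargylic etherification (O-alkylation of the acidic bromophenol by the tertiary propargylic chloride through a copper-bound propargyl cation equivalent) should give the aryl 1,1-dimethylpropargyl ether without competing elimination.

Step 6
Reactants: 15 methyl 3-bromo-4-[(2-methylbut-3-yn-2-yl)oxy]benzoate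
Product: 17 methyl 8-bromo-2,2-dimethyl-2H-chromene-6-carboxylate, via allenylphenol 16 (not isolated)
Conditions: N,N-diethylaniline, 190 °C
Reagents that add atoms: none
Why: Aromatic propargyl Claisen rearrangement to the only free ortho position, tautomerization to allenylphenol 16, 1,5-hydrogen shift and 6π oxa-electrocyclization should close the dimethylpyran ring D in one thermal operation.

Step 7
Reactants: 17 methyl 8-bromo-2,2-dimethyl-2H-chromene-6-carboxylate, 18 tributyl(3-methylbut-2-en-1-yl)stannane
Product: 19 methyl 2,2-dimethyl-8-(3-methylbut-2-en-1-yl)-2H-chromene-6-carboxylate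
Conditions: Pd(PPh3)4 (5 mol %), DMF, 100 °C
Reagents that add atoms: none
Why: Stille coupling of the aryl bromide with the prenylstannane transfers the allyl group through its unsubstituted α-carbon and should give the linear prenyl arene, with the ester and the chromene untouched.

Step 8
Reactants: 19 methyl 2,2-dimethyl-8-(3-methylbut-2-en-1-yl)-2H-chromene-6-carboxylate, 20 N-methoxy-N-methylacetamide
Product: 22 3-[2,2-dimethyl-8-(3-methylbut-2-en-1-yl)-2H-chromen-6-yl]-N-methoxy-N-methyl-3-oxopropanamide, via lithium enolate 21 (not isolated)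
Conditions: 20 (2.2 equiv), LiN(iPr)2 (2.2 equiv), THF, −78 °C; then 19, −78 → 0 °C; aq NH4Cl
Reagents that add atoms: none
Why: Claisen condensation of lithium enolate 21 with the unhindered methyl ester is driven by deprotonation of the β-keto amide by the second equivalent of enolate, and the N-methoxy-N-methyl amide is kept as the acyl donor for the key step.

Step 9
Reactants: 22 3-[2,2-dimethyl-8-(3-methylbut-2-en-1-yl)-2H-chromen-6-yl]-N-methoxy-N-methyl-3-oxopropanamide
Product: 23 (3S)-3-[2,2-dimethyl-8-(3-methylbut-2-en-1-yl)-2H-chromen-6-yl]-3-hydroxy-N-methoxy-N-methylpropanamide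
Conditions: RuCl[(S,S)-TsDPEN](p-cymene) (1 mol %), HCO2H/Et3N (5:2 azeotrope), DMF, 40 °C
Reagents that add atoms: none
Why: Noyori-type asymmetric transfer hydrogenation of the aryl ketone (outer-sphere hydride and proton transfer) with the (S,S)-ligand should give the (S)-carbinol, the aryl group being placed by its CH/π contact with the p-cymene ligand as for acetophenone, while the alkenes and the amide are inert to the ruthenium hydride.

Step 10
Reactants: 23 (3S)-3-[2,2-dimethyl-8-(3-methylbut-2-en-1-yl)-2H-chromen-6-yl]-3-hydroxy-N-methoxy-N-methylpropanamide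
Product: 24 (3S)-3-[2,2-dimethyl-8-(3-methylbut-2-en-1-yl)-2H-chromen-6-yl]-N-methoxy-N-methyl-3-[(trimethylsilyl)oxy]propanamide
Conditions: TMSCl, imidazole, CH2Cl2, 0 °C
Reagents that add atoms: chlorotrimethylsilane (TMSCl), C[Si](C)(C)Cl
Why: Silylation of the secondary alcohol (silyl ether formation) gives a proton-free precursor from which fluoride can release the alkoxide in the key step.

Step 11
Reactants: 24 (3S)-3-[2,2-dimethyl-8-(3-methylbut-2-en-1-yl)-2H-chromen-6-yl]-N-methoxy-N-methyl-3-[(trimethylsilyl)oxy]propanamide, 12 3,5-bis(methoxymethoxy)-2-(3-methylbut-2-en-1-yl)-6-(trimethylsilyl)phenyl trifluoromethanesulfonate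
Product: 29 (2S)-2-[2,2-dimethyl-8-(3-methylbut-2-en-1-yl)-2H-chromen-6-yl]-5,7-bis(methoxymethoxy)-8-(3-methylbut-2-en-1-yl)-2,3-dihydro-4H-chromen-4-one, via cesium alkoxide 25 (not isolated), via aryne 26 (not isolated), via aryl anion 27 (not isolated), via tetrahedral adduct 28 (not isolated)
Conditions: 12 (1.5 equiv), CsF (3.5 equiv), 18-crown-6, anhydrous THF, 0 °C → rt; aq NH4Cl/pH 7 phosphate buffer, 0 °C
Reagents that add atoms: none
Why: Proposed new method: fluoride cleaves the O–SiMe3 bond of 24 and the C–SiMe3 bond of 12, so that the proton-free alkoxide 25 and the aryne 26 (triple bond C4a≡C8a) are formed side by side; 25 adds to C8a and the resulting C4a carbanion 27 attacks the Weinreb amide carbonyl (C4) that now sits six atoms away, which forms the C4–C4a bond and closes ring C by a 6-exo-trig acylation. The closest known reaction type is the fluoride-mediated annulation of arynes with salicylate esters to xanthones (heteroatom addition to the aryne followed by intramolecular acylation of the aryl anion); an aliphatic β-oxy amide has not been used in this role. No stereocenter is created: C2 is carried over from 24 with retention because its C–O bond is never broken, and the N-methoxy-N-methyl tetrahedral adduct 28 keeps C4 masked until the buffered quench, so that no enolizable ketone meets base and ring C cannot open by β-elimination. The step needs O-addition at C8a and not at C4a, which the C5 methoxymethoxy group secures by polarizing the aryne (inductive stabilization of negative charge at the adjacent C4a is expected to outweigh the steric bias of the C8 prenyl group), and it needs acylation to outrun protonation of 27, which the absence of any O–H donor (silyl ether as the alkoxide source, cesium as the counter-ion) secures.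

Step 12
Reactants: 29 (2S)-2-[2,2-dimethyl-8-(3-methylbut-2-en-1-yl)-2H-chromen-6-yl]-5,7-bis(methoxymethoxy)-8-(3-methylbut-2-en-1-yl)-2,3-dihydro-4H-chromen-4-one
Product: 30 maackiaflavanone B, (2S)-2-[2,2-dimethyl-8-(3-methylbut-2-en-1-yl)-2H-chromen-6-yl]-5,7-dihydroxy-8-(3-methylbut-2-en-1-yl)-2,3-dihydro-4H-chromen-4-one
Conditions: HCl (3 M aq), MeOH, 45 °C
Reagents that add atoms: none
Why: Acid-catalyzed solvolysis of the two MOM acetals (transacetalization to dimethoxymethane) frees the C5 and C7 phenols under conditions mild enough for the prenyl groups, the chromene and the C2 stereocenter, which is configurationally stable in acid.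

**Compound list**

1 | phloroglucinol (benzene-1,3,5-triol) | Oc1cc(O)cc(O)c1 | starting material
2 | 3,5-bis(methoxymethoxy)phenol | COCOc1cc(O)cc(OCOC)c1 | intermediate
3 | 3,5-bis(methoxymethoxy)phenyl N-isopropylcarbamate | CC(C)NC(=O)Oc1cc(OCOC)cc(OCOC)c1 | intermediate
4 | prenyl bromide (1-bromo-3-methylbut-2-ene) | CC(C)=CCBr | starting material
5 | 3,5-bis(methoxymethoxy)phenyl N-(tert-butyldimethylsilyl)-N-isopropylcarbamate (N-silyl carbamate) | CC(C)N([Si](C)(C)C(C)(C)C)C(=O)Oc1cc(OCOC)cc(OCOC)c1 | intermediate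
6 | 2-lithio-3,5-bis(methoxymethoxy)phenyl N-(tert-butyldimethylsilyl)-N-isopropylcarbamate (first aryllithium) | CC(C)N([Si](C)(C)C(C)(C)C)C(=O)Oc1c([Li])c(OCOC)cc(OCOC)c1 | intermediate
7 | 3,5-bis(methoxymethoxy)-2-(trimethylsilyl)phenyl N-(tert-butyldimethylsilyl)-N-isopropylcarbamate (C-silylated N-silyl carbamate) | CC(C)N([Si](C)(C)C(C)(C)C)C(=O)Oc1c([Si](C)(C)C)c(OCOC)cc(OCOC)c1 | intermediate
8 | 6-lithio-3,5-bis(methoxymethoxy)-2-(trimethylsilyl)phenyl N-(tert-butyldimethylsilyl)-N-isopropylcarbamate (second aryllithium) | CC(C)N([Si](C)(C)C(C)(C)C)C(=O)Oc1c([Si](C)(C)C)c(OCOC)cc(OCOC)c1[Li] | intermediate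
9 | 3,5-bis(methoxymethoxy)-2-(3-methylbut-2-en-1-yl)-6-(trimethylsilyl)phenyl N-(tert-butyldimethylsilyl)-N-isopropylcarbamate (prenylated N-silyl carbamate) | CC(C)N([Si](C)(C)C(C)(C)C)C(=O)Oc1c([Si](C)(C)C)c(OCOC)cc(OCOC)c1CC=C(C)C | intermediate
10 | 3,5-bis(methoxymethoxy)-2-(3-methylbut-2-en-1-yl)-6-(trimethylsilyl)phenyl N-isopropylcarbamate | CC(C)NC(=O)Oc1c([Si](C)(C)C)c(OCOC)cc(OCOC)c1CC=C(C)C | intermediate
11 | 3,5-bis(methoxymethoxy)-2-(3-methylbut-2-en-1-yl)-6-(trimethylsilyl)phenol (silylphenol, present as its DBU salt) | Oc1c([Si](C)(C)C)c(OCOC)cc(OCOC)c1CC=C(C)C | intermediate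
12 | 3,5-bis(methoxymethoxy)-2-(3-methylbut-2-en-1-yl)-6-(trimethylsilyl)phenyl trifluoromethanesulfonate | O=S(=O)(Oc1c([Si](C)(C)C)c(OCOC)cc(OCOC)c1CC=C(C)C)C(F)(F)F | intermediate
13 | methyl 3-bromo-4-hydroxybenzoate | COC(=O)c1ccc(O)c(Br)c1 | starting material
14 | 3-chloro-3-methylbut-1-yne | C#CC(C)(C)Cl | starting material
15 | methyl 3-bromo-4-[(2-methylbut-3-yn-2-yl)oxy]benzoate | COC(=O)c1ccc(OC(C)(C)C#C)c(Br)c1 | intermediate
16 | methyl 3-bromo-4-hydroxy-5-(3-methylbuta-1,2-dien-1-yl)benzoate (allenylphenol) | COC(=O)c1cc(Br)c(O)c(C=C=C(C)C)c1 | intermediate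
17 | methyl 8-bromo-2,2-dimethyl-2H-chromene-6-carboxylate | COC(=O)c1cc(Br)c2OC(C)(C)C=Cc2c1 | intermediate
18 | tributyl(3-methylbut-2-en-1-yl)stannane | CCCC[Sn](CCCC)(CCCC)CC=C(C)C | starting material
19 | methyl 2,2-dimethyl-8-(3-methylbut-2-en-1-yl)-2H-chromene-6-carboxylate | COC(=O)c1cc(CC=C(C)C)c2OC(C)(C)C=Cc2c1 | intermediate
20 | N-methoxy-N-methylacetamide | CC(=O)N(C)OC | starting material
21 | lithium enolate of N-methoxy-N-methylacetamide | C=C(O[Li])N(C)OC | intermediate
22 | 3-[2,2-dimethyl-8-(3-methylbut-2-en-1-yl)-2H-chromen-6-yl]-N-methoxy-N-methyl-3-oxopropanamide | CON(C)C(=O)CC(=O)c1cc(CC=C(C)C)c2OC(C)(C)C=Cc2c1 | intermediate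
23 | (3S)-3-[2,2-dimethyl-8-(3-methylbut-2-en-1-yl)-2H-chromen-6-yl]-3-hydroxy-N-methoxy-N-methylpropanamide | CON(C)C(=O)C[C@H](O)c1cc(CC=C(C)C)c2OC(C)(C)C=Cc2c1 | intermediate
24 | (3S)-3-[2,2-dimethyl-8-(3-methylbut-2-en-1-yl)-2H-chromen-6-yl]-N-methoxy-N-methyl-3-[(trimethylsilyl)oxy]propanamide | CON(C)C(=O)C[C@H](O[Si](C)(C)C)c1cc(CC=C(C)C)c2OC(C)(C)C=Cc2c1 | intermediate
25 | cesium (1S)-1-[2,2-dimethyl-8-(3-methylbut-2-en-1-yl)-2H-chromen-6-yl]-3-[methoxy(methyl)amino]-3-oxopropan-1-olate (cesium alkoxide) | CON(C)C(=O)C[C@H]([O-])c1cc(CC=C(C)C)c2OC(C)(C)C=Cc2c1.[Cs+] | intermediate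
26 | 1,2-didehydro-4,6-bis(methoxymethoxy)-3-(3-methylbut-2-en-1-yl)benzene (aryne, triple bond C4a≡C8a) | C1#CC(CC=C(C)C)=C(OCOC)C=C1OCOC | intermediate
27 | cesium salt of the C4a carbanion of the (S)-aryl ether formed by addition of 25 to C8a of 26 (aryl anion) | CON(C)C(=O)C[C@H](Oc1c(CC=C(C)C)c(OCOC)cc(OCOC)[c-]1)c1cc(CC=C(C)C)c2OC(C)(C)C=Cc2c1.[Cs+] | intermediate
28 | cesium (2S)-2-[2,2-dimethyl-8-(3-methylbut-2-en-1-yl)-2H-chromen-6-yl]-4-[methoxy(methyl)amino]-5,7-bis(methoxymethoxy)-8-(3-methylbut-2-en-1-yl)chroman-4-olate (tetrahedral adduct, C4 configuration undefined) | CC(C)=CCc1cc([C@@H]2CC([O-])(N(C)OC)c3c(OCOC)cc(OCOC)c(CC=C(C)C)c3O2)cc2c1OC(C)(C)C=C2.[Cs+] | intermediate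
29 | (2S)-2-[2,2-dimethyl-8-(3-methylbut-2-en-1-yl)-2H-chromen-6-yl]-5,7-bis(methoxymethoxy)-8-(3-methylbut-2-en-1-yl)-2,3-dihydro-4H-chromen-4-one | CC(C)=CCc1cc([C@@H]2CC(=O)c3c(OCOC)cc(OCOC)c(CC=C(C)C)c3O2)cc2c1OC(C)(C)C=C2 | intermediate
30 | maackiaflavanone B, (2S)-2-[2,2-dimethyl-8-(3-methylbut-2-en-1-yl)-2H-chromen-6-yl]-5,7-dihydroxy-8-(3-methylbut-2-en-1-yl)-2,3-dihydro-4H-chromen-4-one | CC(C)=CCc1cc([C@@H]2CC(=O)c3c(O)cc(O)c(CC=C(C)C)c3O2)cc2c1OC(C)(C)C=C2 | target

**Totals**

Total step count: 12 (steps 1–4 for the ring A fragment, steps 5–10 for the ring B/D fragment, steps 11 and 12 after the union).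
Longest linear sequence: 8 steps (steps 5–12, from 13).

**Steps most likely to fail**

1. Step 11 (Proposed new method). What may go wrong:
- retro-aldol cleavage or β-elimination of the cesium alkoxide before it meets the aryne;
- addition of the alkoxide at C4a instead of C8a because the prenyl group shields C8a;
- proton transfer from C3–H to the aryl anion in place of acylation, followed by loss of the phenoxide;
- early collapse of the tetrahedral adduct, after which base opens ring C and erodes the configuration at C2.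

Fallback (known chemistry; sets out from 3 and 22, returns at 29): 3 is prenylated by the in situ N-silylation and ortho-lithiation procedure of the first half of step 3, with 4 and catalytic CuBr·SMe2 as the quench, which gives 3,5-bis(methoxymethoxy)-2-(3-methylbut-2-en-1-yl)phenyl N-isopropylcarbamate F1. A second ortho-lithiation under the same conditions with iodine quench gives 2-iodo-3,5-bis(methoxymethoxy)-6-(3-methylbut-2-en-1-yl)phenyl N-isopropylcarbamate F2; ring metalation between the two oxygen directors is expected to be kinetically preferred over lateral metalation with n-BuLi/TMEDA at −78 °C. DBU/Et2NH frees 2-iodo-3,5-bis(methoxymethoxy)-6-(3-methylbut-2-en-1-yl)phenol F3. Ketone 22 is reduced with RuCl[(R,R)-TsDPEN](p-cymene) and HCO2H/Et3N to (3R)-3-[2,2-dimethyl-8-(3-methylbut-2-en-1-yl)-2H-chromen-6-yl]-3-hydroxy-N-methoxy-N-methylpropanamide F4. Mitsunobu etherification of F3 with F4 (PPh3, DIAD, THF, high concentration, sonication) should invert the carbinol carbon and give (3S)-3-[2,2-dimethyl-8-(3-methylbut-2-en-1-yl)-2H-chromen-6-yl]-3-[2-iodo-3,5-bis(methoxymethoxy)-6-(3-methylbut-2-en-1-yl)phenoxy]-N-methoxy-N-methylpropanamide F5. Iodine–magnesium exchange (iPrMgCl·LiCl, THF, −40 °C) then closes the same C4–C4a bond by Parham-type cyclization onto the Weinreb amide and should give 29 after a buffered quench.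

2. Step 3. What may go wrong: incomplete second lithiation in the salt-laden one-flask mixture, or sluggish allylation of the hindered aryllithium, which lets anionic Fries migration of the carbamoyl group, attack at the tertiary terminus of the allyl bromide, or lithiation between the two MOM ethers compete.

Fallback (sets out from 3, returns at 10): the two metalations are separated and the organolithium allylation is replaced by a cross-coupling. Step 3 is stopped after the TMSCl quench and worked up with aq NaHSO4, which hydrolyzes the N–Si bond of 7 and should give purified 3,5-bis(methoxymethoxy)-2-(trimethylsilyl)phenyl N-isopropylcarbamate F6. F6 is N-silylated (TBSOTf, TMEDA) and lithiated (n-BuLi, TMEDA, −78 °C) in a fresh flask, which leads back to 7 and 8 free of salts and of residual TMSCl. Aryllithium 8 is quenched with iodine at −78 °C to give 2-iodo-3,5-bis(methoxymethoxy)-6-(trimethylsilyl)phenyl N-(tert-butyldimethylsilyl)-N-isopropylcarbamate F7, which the acidic work-up hydrolyzes to 2-iodo-3,5-bis(methoxymethoxy)-6-(trimethylsilyl)phenyl N-isopropylcarbamate F8. Stille coupling of F8 with 18 (Pd(PPh3)4, DMF, 90 °C) should then give 10.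

3. Step 8. What may go wrong: slow acylation of the amide enolate by the electron-rich benzoate, so that self-condensation or decomposition of the enolate on warming takes over.

Fallback (sets out from 19, returns at 22): i-Bu2AlH (CH2Cl2, −78 → 0 °C) reduces 19 to [2,2-dimethyl-8-(3-methylbut-2-en-1-yl)-2H-chromen-6-yl]methanol F9. MnO2 (CH2Cl2, rt) oxidizes it to 2,2-dimethyl-8-(3-methylbut-2-en-1-yl)-2H-chromene-6-carbaldehyde F10. Aldol addition of enolate 21 (THF, −78 °C) gives racemic 3-[2,2-dimethyl-8-(3-methylbut-2-en-1-yl)-2H-chromen-6-yl]-3-hydroxy-N-methoxy-N-methylpropanamide F11, and Dess–Martin periodinane (NaHCO3, CH2Cl2) oxidizes F11 to 22.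

**Further compounds**

F1 | step 11 | 3,5-bis(methoxymethoxy)-2-(3-methylbut-2-en-1-yl)phenyl N-isopropylcarbamate | CC(C)NC(=O)Oc1cc(OCOC)cc(OCOC)c1CC=C(C)C
F2 | step 11 | 2-iodo-3,5-bis(methoxymethoxy)-6-(3-methylbut-2-en-1-yl)phenyl N-isopropylcarbamate | CC(C)NC(=O)Oc1c(I)c(OCOC)cc(OCOC)c1CC=C(C)C
F3 | step 11 | 2-iodo-3,5-bis(methoxymethoxy)-6-(3-methylbut-2-en-1-yl)phenol | Oc1c(I)c(OCOC)cc(OCOC)c1CC=C(C)C
F4 | step 11 | (3R)-3-[2,2-dimethyl-8-(3-methylbut-2-en-1-yl)-2H-chromen-6-yl]-3-hydroxy-N-methoxy-N-methylpropanamide | CON(C)C(=O)C[C@@H](O)c1cc(CC=C(C)C)c2OC(C)(C)C=Cc2c1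
F5 | step 11 | (3S)-3-[2,2-dimethyl-8-(3-methylbut-2-en-1-yl)-2H-chromen-6-yl]-3-[2-iodo-3,5-bis(methoxymethoxy)-6-(3-methylbut-2-en-1-yl)phenoxy]-N-methoxy-N-methylpropanamide | CON(C)C(=O)C[C@H](Oc1c(I)c(OCOC)cc(OCOC)c1CC=C(C)C)c1cc(CC=C(C)C)c2OC(C)(C)C=Cc2c1
F6 | step 3 | 3,5-bis(methoxymethoxy)-2-(trimethylsilyl)phenyl N-isopropylcarbamate | CC(C)NC(=O)Oc1c([Si](C)(C)C)c(OCOC)cc(OCOC)c1
F7 | step 3 | 2-iodo-3,5-bis(methoxymethoxy)-6-(trimethylsilyl)phenyl N-(tert-butyldimethylsilyl)-N-isopropylcarbamate | CC(C)N([Si](C)(C)C(C)(C)C)C(=O)Oc1c([Si](C)(C)C)c(OCOC)cc(OCOC)c1I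
F8 | step 3 | 2-iodo-3,5-bis(methoxymethoxy)-6-(trimethylsilyl)phenyl N-isopropylcarbamate | CC(C)NC(=O)Oc1c([Si](C)(C)C)c(OCOC)cc(OCOC)c1I
F9 | step 8 | [2,2-dimethyl-8-(3-methylbut-2-en-1-yl)-2H-chromen-6-yl]methanol | OCc1cc(CC=C(C)C)c2OC(C)(C)C=Cc2c1
F10 | step 8 | 2,2-dimethyl-8-(3-methylbut-2-en-1-yl)-2H-chromene-6-carbaldehyde | O=Cc1cc(CC=C(C)C)c2OC(C)(C)C=Cc2c1
F11 | step 8 | racemic 3-[2,2-dimethyl-8-(3-methylbut-2-en-1-yl)-2H-chromen-6-yl]-3-hydroxy-N-methoxy-N-methylpropanamide | CON(C)C(=O)CC(O)c1cc(CC=C(C)C)c2OC(C)(C)C=Cc2c1
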